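**Plan**

- Retrosynthesis: the three MOM ethers are removed last. Ring C is then cut at C2–C3 and at O1–C8a, which gives an aryl aldehyde (C2 and O1, ring B) and a 2'-fluoroaryl methyl ketone as its enol silane (C3, C4, ring A with F on C8a).
- The feature that allows this is the C4 carbonyl of ring C. It makes C3 an enol(ate) carbon and, being ortho to C8a of ring A, activates a C8a–F bond for SNAr. Ring A has no 5-substituent, so C8a is the only activated position.
- Forward, ring A piece: 4-bromo-3-fluorophenol is MOM-protected, lithiated and prenylated between F and OMOM, converted from Br to acetyl, and turned into the enol silane.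
- Forward, ring B piece: 3-bromo-4,5-dihydroxybenzaldehyde is bis-MOM-protected and prenylated by Stille coupling.
- Ring C, the only ring formed, arises in one flask by a catalytic enantioselective Mukaiyama aldol followed by fluoride-relayed SNAr closure; deprotection ends the route.
- Stereochemistry: C2 (S) comes from catalyst-controlled Si-face addition to the aldehyde. Its C–O bond is made in the aldol stage and is not broken in the closure.

Key step: step 7

Assumption: the N-tosyltryptophan-derived B-butyl oxazaborolidinone is taken to show its usual sense of induction with aromatic aldehydes (catalyst from (S)-tryptophan gives Re-face attack), so the (R)-tryptophan-derived catalyst is specified for Si-face attack; the antipode is equally available should a test run show the opposite sense.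

**Route**

Step 1
Reactants: 1 4-bromo-3-fluorophenol
Product: 2 1-bromo-2-fluoro-4-(methoxymethoxy)benzene
Conditions: MOMCl, i-Pr2NEt, CH2Cl2, 0 → 23 °C
Reagents that add atoms: chloromethyl methyl ether, COCCl
Why: O-alkylation of the phenol with the α-chloro ether gives the MOM acetal, which survives the organolithium steps and later directs the lithiation.

Step 2
Reactants: 2 1-bromo-2-fluoro-4-(methoxymethoxy)benzene
Product: 5 1-bromo-2-fluoro-4-(methoxymethoxy)-3-(3-methylbut-2-en-1-yl)benzene, via aryllithium 3 (not isolated), via arylcopper 4 (not isolated)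
Conditions: LDA, THF, −78 °C; CuBr·SMe2, −78 °C; prenyl bromide, −78 → 0 °C
Reagents that add atoms: 1-bromo-3-methylbut-2-ene (prenyl bromide), CC(C)=CCBr
Why: Directed ortho-metalation removes the most acidic proton, the one flanked by F and OMOM, while LDA leaves the C–Br bond alone; transmetalation to copper stabilises the ortho-fluoro aryl anion against LiF loss, and the arylcopper should couple with prenyl bromide at the primary carbon (SN2).

Step 3
Reactants: 5 1-bromo-2-fluoro-4-(methoxymethoxy)-3-(3-methylbut-2-en-1-yl)benzene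
Product: 7 1-[2-fluoro-4-(methoxymethoxy)-3-(3-methylbut-2-en-1-yl)phenyl]ethan-1-one, via aryllithium 6 (not isolated)
Conditions: n-BuLi, THF, −78 °C; N-methoxy-N-methylacetamide, −78 °C; aq NH4Cl
Reagents that add atoms: N-methoxy-N-methylacetamide, CC(=O)N(C)OC
Why: Bromine–lithium exchange is faster than any deprotonation at −78 °C, where the ortho-fluoro aryllithium is stable, and acylation with the N-methoxy-N-methylamide stops at the ketone without over-addition.

Step 4
Reactants: 7 1-[2-fluoro-4-(methoxymethoxy)-3-(3-methylbut-2-en-1-yl)phenyl]ethan-1-one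
Product: 9 {1-[2-fluoro-4-(methoxymethoxy)-3-(3-methylbut-2-en-1-yl)phenyl]ethenyloxy}trimethylsilane, via lithium enolate 8 (not isolated)
Conditions: LiHMDS, THF, −78 °C; TMSCl, −78 → 0 °C; non-aqueous work-up (pentane, filtration)
Reagents that add atoms: chlorotrimethylsilane, C[Si](C)(C)Cl
Why: Deprotonation at the only enolisable position and O-silylation of the lithium enolate give the enol silane for the Mukaiyama aldol; the MOM ether and the aryl fluoride are inert to LiHMDS at −78 °C.

Step 5
Reactants: 10 3-bromo-4,5-dihydroxybenzaldehyde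
Product: 11 3-bromo-4,5-bis(methoxymethoxy)benzaldehyde
Conditions: MOMCl (2.5 equiv), i-Pr2NEt, CH2Cl2, 0 → 23 °C
Reagents that add atoms: chloromethyl methyl ether, COCCl
Why: Double O-alkylation of the catechol gives acetals that are stable to Pd(0), to a boron Lewis acid at −78 °C and to fluoride.

Step 6
Reactants: 11 3-bromo-4,5-bis(methoxymethoxy)benzaldehyde
Product: 12 3,4-bis(methoxymethoxy)-5-(3-methylbut-2-en-1-yl)benzaldehyde
Conditions: tributyl(3-methylbut-2-en-1-yl)stannane, Pd(PPh3)4 (5 mol%), DMF, 90 °C
Reagents that add atoms: tributyl(3-methylbut-2-en-1-yl)stannane, CCCC[Sn](CCCC)(CCCC)CC=C(C)C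
Why: Stille coupling under neutral conditions leaves the aldehyde untouched, and the allylic stannane should transfer the prenyl group through its less hindered terminus to give the linear 3-methylbut-2-enyl arene.

Step 7
Reactants: 9 {1-[2-fluoro-4-(methoxymethoxy)-3-(3-methylbut-2-en-1-yl)phenyl]ethenyloxy}trimethylsilane; 12 3,4-bis(methoxymethoxy)-5-(3-methylbut-2-en-1-yl)benzaldehyde
Product: 15 (2S)-2-[3,4-bis(methoxymethoxy)-5-(3-methylbut-2-en-1-yl)phenyl]-7-(methoxymethoxy)-8-(3-methylbut-2-en-1-yl)-2,3-dihydro-4H-chromen-4-one, via silyl aldol 13 (not isolated), via caesium alkoxide 14 (not isolated)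
Conditions: 9 (1.0 equiv), 12 (1.1 equiv), (4R)-2-butyl-4-(indol-3-ylmethyl)-3-tosyl-1,3,2-oxazaborolidin-5-one (20 mol%), EtCN, −78 °C; then anhydrous CsF (0.5 equiv), DMF, −40 → 20 °C; pH 7 buffer
Reagents that add atoms: none
Why: Proposed new method: in the first stage the boron-bound aldehyde 12 is attacked on its Si face by enol silane 9 through an open transition state and silyl transfer gives 13; in the second stage fluoride unmasks alkoxide 14, which adds to C8a and expels fluoride by addition–elimination, so that fluoride is a chain carrier and Me3SiF the only by-product. The closest known reaction types are the oxazaborolidinone-catalysed enantioselective Mukaiyama aldol of aryl methyl ketone enol silanes with aromatic aldehydes, the fluoride-promoted SNAr etherification of silyl ethers with activated aryl fluorides, and base-induced addition/SNAr annulations of 2-fluoroaryl ketones; what is new is their union in one flask to a flavanone. Ring C, the only ring formed, closes in a 6-endo-trig attack of the C2 oxygen on C8a of the C8a=C4a–C4=O unit, whose σ-adduct is an enolate of the C4 carbonyl. C2 is set in the aldol stage by the catalyst (indole shielding of the Re face of the formyl group) and passes through the closure unchanged, because the C2–O bond is already in place and is not broken. The step needs enantiofacial control and a closure that is faster than retro-aldol cleavage or E1cB loss of the oxygen from 14: the catalyst secures the first, and the second rests on the intramolecular six-membered closure onto a fluoride ortho to the carbonyl, on the low standing concentration of 14 under substoichiometric fluoride, and on the 7-OMOM group lying meta to C8a so that it does not donate directly to the carbon under attack.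

Step 8
Reactants: 15 (2S)-2-[3,4-bis(methoxymethoxy)-5-(3-methylbut-2-en-1-yl)phenyl]-7-(methoxymethoxy)-8-(3-methylbut-2-en-1-yl)-2,3-dihydro-4H-chromen-4-one
Product: 16 (2S)-2-[3,4-dihydroxy-5-(3-methylbut-2-en-1-yl)phenyl]-7-hydroxy-8-(3-methylbut-2-en-1-yl)-2,3-dihydro-4H-chromen-4-one
Conditions: HCl (1.25 M in MeOH), 23 °C
Reagents that add atoms: none
Why: Acid-catalysed acetal exchange with methanol should remove the three MOM groups at room temperature, where the trisubstituted alkenes are not protonated at a competitive rate and the flavanone stereocentre, which is labile only to base, is kept.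

**Compound list**

1 | 4-bromo-3-fluorophenol | Oc1ccc(Br)c(F)c1 | starting material
2 | 1-bromo-2-fluoro-4-(methoxymethoxy)benzene | COCOc1ccc(Br)c(F)c1 | intermediate
3 | [3-bromo-2-fluoro-6-(methoxymethoxy)phenyl]lithium | COCOc1ccc(Br)c(F)c1[Li] | intermediate
4 | [3-bromo-2-fluoro-6-(methoxymethoxy)phenyl]copper | COCOc1ccc(Br)c(F)c1[Cu] | intermediate
5 | 1-bromo-2-fluoro-4-(methoxymethoxy)-3-(3-methylbut-2-en-1-yl)benzene | COCOc1ccc(Br)c(F)c1CC=C(C)C | intermediate
6 | [2-fluoro-4-(methoxymethoxy)-3-(3-methylbut-2-en-1-yl)phenyl]lithium | [Li]c1ccc(OCOC)c(CC=C(C)C)c1F | intermediate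
7 | 1-[2-fluoro-4-(methoxymethoxy)-3-(3-methylbut-2-en-1-yl)phenyl]ethan-1-one | CC(=O)c1ccc(OCOC)c(CC=C(C)C)c1F | intermediate
8 | lithium 1-[2-fluoro-4-(methoxymethoxy)-3-(3-methylbut-2-en-1-yl)phenyl]ethen-1-olate | [Li]OC(=C)c1ccc(OCOC)c(CC=C(C)C)c1F | intermediate
9 | {1-[2-fluoro-4-(methoxymethoxy)-3-(3-methylbut-2-en-1-yl)phenyl]ethenyloxy}trimethylsilane | C=C(O[Si](C)(C)C)c1ccc(OCOC)c(CC=C(C)C)c1F | intermediate
10 | 3-bromo-4,5-dihydroxybenzaldehyde | O=Cc1cc(Br)c(O)c(O)c1 | starting material
11 | 3-bromo-4,5-bis(methoxymethoxy)benzaldehyde | O=Cc1cc(Br)c(OCOC)c(OCOC)c1 | intermediate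
12 | 3,4-bis(methoxymethoxy)-5-(3-methylbut-2-en-1-yl)benzaldehyde | CC(C)=CCc1cc(C=O)cc(OCOC)c1OCOC | intermediate
13 | (3S)-3-[3,4-bis(methoxymethoxy)-5-(3-methylbut-2-en-1-yl)phenyl]-1-[2-fluoro-4-(methoxymethoxy)-3-(3-methylbut-2-en-1-yl)phenyl]-3-(trimethylsilyloxy)propan-1-one | CC(C)=CCc1cc([C@@H](O[Si](C)(C)C)CC(=O)c2ccc(OCOC)c(CC=C(C)C)c2F)cc(OCOC)c1OCOC | intermediate
14 | caesium (1S)-1-[3,4-bis(methoxymethoxy)-5-(3-methylbut-2-en-1-yl)phenyl]-3-[2-fluoro-4-(methoxymethoxy)-3-(3-methylbut-2-en-1-yl)phenyl]-3-oxopropan-1-olate | CC(C)=CCc1cc([C@@H]([O-])CC(=O)c2ccc(OCOC)c(CC=C(C)C)c2F)cc(OCOC)c1OCOC.[Cs+] | intermediate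
15 | (2S)-2-[3,4-bis(methoxymethoxy)-5-(3-methylbut-2-en-1-yl)phenyl]-7-(methoxymethoxy)-8-(3-methylbut-2-en-1-yl)-2,3-dihydro-4H-chromen-4-one | CC(C)=CCc1cc([C@@H]2CC(=O)c3ccc(OCOC)c(CC=C(C)C)c3O2)cc(OCOC)c1OCOC | intermediate
16 | (2S)-2-[3,4-dihydroxy-5-(3-methylbut-2-en-1-yl)phenyl]-7-hydroxy-8-(3-methylbut-2-en-1-yl)-2,3-dihydro-4H-chromen-4-one | CC(C)=CCc1cc([C@@H]2CC(=O)c3ccc(O)c(CC=C(C)C)c3O2)cc(O)c1O | target

**Count**

Total steps: 8. Longest linear sequence: 6 (steps 1, 2, 3, 4, 7, 8); steps 5 and 6 form the second branch.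

**Steps most likely to fail**

1. Step 7 (proposed new method). What may go wrong:
- poor facial selectivity in the aldol stage if the acetal oxygens compete with the aldehyde for boron;
- retro-aldol cleavage or E1cB loss of the oxygen from the alkoxide before ring closure, which lowers enantiopurity or leads to an open-chain enone;
- fluoride-induced ring opening of the product with loss of configuration.

The fallback uses known chemistry and a different bond set (C2–C3 by condensation, O1–C2 by oxa-Michael addition). It sets out from ketone 7 and aldehyde 12. Fluoride in 7 is exchanged for hydroxide by SNAr (KOH, DMSO–H2O, 80 °C) to give 1-[2-hydroxy-4-(methoxymethoxy)-3-(3-methylbut-2-en-1-yl)phenyl]ethan-1-one F1. Claisen–Schmidt condensation of F1 with 12 (KOH, EtOH, 20 °C) should give the (E)-2'-hydroxychalcone F2. NaOAc in refluxing EtOH closes it to the racemic flavanone F3. Preparative HPLC on a chiral stationary phase then delivers the (2S)-enantiomer, which is 15, where the fallback rejoins the route; the (2R)-enantiomer F4 is set aside.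

2. Step 2. What may go wrong:
- loss of LiF from the aryllithium (aryne formation) if the solution warms before transmetalation;
- incomplete lithium-to-copper exchange;
- attack of the arylcopper at the tertiary terminus of prenyl bromide (SN2'), giving the 1,1-dimethylallyl isomer.

The fallback sets out from 2 by way of aryllithium 3. Iodine is added at −78 °C, a quench that needs no warming, to give 1-bromo-2-fluoro-3-iodo-4-(methoxymethoxy)benzene F5. A chemoselective Stille coupling at the C–I bond with tributyl(3-methylbut-2-en-1-yl)stannane (Pd2(dba)3, AsPh3, CuI, DMF, 50 °C) should then give 5, where the fallback rejoins the route.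

3. Step 6. What may go wrong:
- allylic transposition during transmetalation, giving the branched 1,1-dimethylallyl arene;
- slow oxidative addition next to the OMOM group with competing protodestannylation.

The fallback sets out from 11. Stille coupling with allyltributylstannane (Pd(PPh3)4, DMF, 90 °C), which has no regiochemical ambiguity, gives 3,4-bis(methoxymethoxy)-5-(prop-2-en-1-yl)benzaldehyde F6. Olefin cross-metathesis of F6 with excess 2-methylbut-2-ene (second-generation Ru benzylidene catalyst, CH2Cl2, 40 °C) converts the allyl into the prenyl group and returns to the route at 12.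

**Further compounds**

F1 | step 7 | 1-[2-hydroxy-4-(methoxymethoxy)-3-(3-methylbut-2-en-1-yl)phenyl]ethan-1-one | CC(=O)c1ccc(OCOC)c(CC=C(C)C)c1O
F2 | step 7 | (2E)-3-[3,4-bis(methoxymethoxy)-5-(3-methylbut-2-en-1-yl)phenyl]-1-[2-hydroxy-4-(methoxymethoxy)-3-(3-methylbut-2-en-1-yl)phenyl]prop-2-en-1-one | CC(C)=CCc1cc(/C=C/C(=O)c2ccc(OCOC)c(CC=C(C)C)c2O)cc(OCOC)c1OCOC
F3 | step 7 | racemic 2-[3,4-bis(methoxymethoxy)-5-(3-methylbut-2-en-1-yl)phenyl]-7-(methoxymethoxy)-8-(3-methylbut-2-en-1-yl)-2,3-dihydro-4H-chromen-4-one | CC(C)=CCc1cc(C2CC(=O)c3ccc(OCOC)c(CC=C(C)C)c3O2)cc(OCOC)c1OCOC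
F4 | step 7 | (2R)-2-[3,4-bis(methoxymethoxy)-5-(3-methylbut-2-en-1-yl)phenyl]-7-(methoxymethoxy)-8-(3-methylbut-2-en-1-yl)-2,3-dihydro-4H-chromen-4-one | CC(C)=CCc1cc([C@H]2CC(=O)c3ccc(OCOC)c(CC=C(C)C)c3O2)cc(OCOC)c1OCOC
F5 | step 2 | 1-bromo-2-fluoro-3-iodo-4-(methoxymethoxy)benzene | COCOc1ccc(Br)c(F)c1I
F6 | step 6 | 3,4-bis(methoxymethoxy)-5-(prop-2-en-1-yl)benzaldehyde | C=CCc1cc(C=O)cc(OCOC)c1OCOC
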